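Atom numbers (C1–O32) follow the order of the heavy atoms in the SMILES string of the target. Nothing in this proposal has been run; the stereochemical assignments were worked out by hand from the SMILES descriptors, and all outcomes are expectations.

## Analysis of the target

The target (C25H32O7) is hexacyclic: ring A is a spiro α,β-unsaturated δ-lactone (C2, O4, C5, C7, C8, C9), ring B a cyclohexane (C9–C12, C21, C22), ring C a cyclopentane (C12, C21, C20, C18, C25), ring D a cyclohexanone (C12, C13, C14, C16, C18, C25), ring E a carbocycle (C14, C16, C18, C25, C30, C31) and ring F a γ-lactone (C25, C26, O27, C28, C30). Rings C and D form a bicyclo[3.2.1]octane, and its one-atom bridge C25 is also a bridgehead of the bicyclo[2.2.2]octane made of rings D and E. There are nine stereocentres (C9, C12, C14, C18, C21, C22, C25, C30, C31), six of them carbons without hydrogen. C30 lies syn to the C13–C14–C16 bridge and C26 syn to C20–C21, ring B is fused through the exo bond of C21, and the C22 hydroxyl is trans to the C9–C2 bond; the C31 hydroxyl and H30 point to the C16 flank and the lactone carbonyl C28 to the C13 flank. Sensitive groups are the β-hydroxy ketone C31/C16 and the β-hydroxy lactone (retro-aldol, elimination), the tertiary C22 carbinol next to quaternary C9 (retro-aldol-type ring opening) and the enoate. The difficulty is the cluster of adjacent fully substituted carbons (C12, C25, C18, C14 and C9–C22) with two carbonyl groups on the neighbours of C25. The strategy rests on ring C: with C25 bridging C12 and C18, the unit C13–C14(C15)–C16 is methacrolein laid across a cyclopentanone.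

## Retrosynthetic reasoning

Rings A and B (35 ⇒ 34). The spiro centre C9 belongs to both rings, so C9–C22 and C2–O4 are cut together. Going forward, a Lewis acid has to make the C9=C2 alkene of 34 attack the C22 ketone and let the ester oxygen trap the C2 cation. This is done last because it needs no base and so leaves the aldol-type functionality of rings E and F alone.

Side chain (34 ⇒ 33 ⇒ 27 + 31). The C9–C10 bond is an sp2–sp3 bond and is cut as a B-alkyl cross-coupling between alkylborane 32, made from alkene 27, and bromodiene 31. The dienoate would not survive enolate, ketene or peracid chemistry, so it is attached only after ring E is closed. Reagent 31 comes from 28 through 30.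

C10 and C11 (27 ⇒ 26 ⇒ 23). The C10 methylene is removed to give aldehyde 26, and C11 is traced back through 25 and 24 to the silyl ether carried in 23. The forward steps must be non-basic because C30–H and the C31 oxygen are now in a β-relationship.

Ring E (23 ⇒ 21). C30–C31 is cut as a reductive (Reformatsky-type) aldol. This bond is chosen because it leaves a non-enolizable aldehyde on quaternary C14 and an α-halo lactone as the only latent nucleophile.

Ring F (21 ⇒ 19 ⇒ 18 ⇒ 17). The lactone oxygen O27 is removed (Baeyer–Villiger), then C25–C30 and C26–C28 are cut as a ketene [2+2] cycloaddition on the exocyclic alkene of 17. This makes quaternary C25 and all lactone carbons in one step, and the chlorine atoms both direct the oxygen insertion and arm C30 for ring E.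

Decoration of the bicycle (17 ⇒ 16 ⇒ 15 ⇒ 14 ⇒ 13). C26 is removed to the C25 ketone and C31 is cut from C14 as an enolate alkoxymethylation. The dioxolane of 15 goes back to the methyl ketone of 14 and, by ozonolysis, to the isopropenyl group of 13, which is a latent C22 ketone that tolerates the annulation.

Redox adjustment (13 ⇒ 12 ⇒ 11 ⇒ 10). The ester carbon C11 must end as CH2 and cannot be reduced once lactone F exists. It is therefore reduced immediately after the annulation together with C25, and C16 and C25 are then oxidized together.

Key disconnection (10 ⇒ 7 + 8). C12–C13 and C16–C18 are cut, which removes ring D and four stereocentres and leaves cyclopentanone 7 and enal 8. Forward, the β-keto ester carbon must add first and the only remaining enolizable ketone position must close second.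

Precursor (7 ⇒ 5 + 6; 5 ⇒ 3 + 4; 3 ⇒ 2 ⇒ 1). The ester is cut from the only α-CH2 of 5, the isopropenyl group is removed as a catalytic asymmetric 1,4-addition to 3, and 3 is the dehydrogenation product of 1 through 2. This sets the single controlling stereocentre C21 by a well-established enantioselective reaction.

## Alternatives that were turned down

Alternative 1: Rings C and B are removed together (C18–C20, C12–C21 and C10–C11) from a preformed bicyclo[2.2.2]octanone holding rings D and E. Forward, its C16 enolate would add through C18 to divinyl ketone A1, the new enolate would close ring C on an exocyclic C12=C11 vinyl sulfone, and the sulfonyl carbanion would close ring B on the second vinyl group, giving isotwistane A2.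
- For: three C–C bonds and two rings in one flask, and ring B arrives directly. On bonds per step and on ring B it is stronger than the chosen plan.
- Against: the first addition comes from a tetrasubstituted enolate onto the polymerization-prone bis-acceptor A1, and the second must create quaternary C12 on a β,β-disubstituted vinyl sulfone. The substrate must already contain C14, C25 and ring E as one enantiomer. Isotwistane A2 still lacks C23, both substituents of C9 and lactone F, and carries a sulfone to be removed.
- Comparison: the chosen annulation makes the same two bridgehead centres from a four-step monocyclic precursor in an order fixed by acidity, by a precedented reaction type.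

Alternative 2: Rings D, E and F are taken back to a benzene ring (C18–C20, C25–C30, C14–C31). Forward, an aryl allylic ether would undergo ortho-Claisen rearrangement to the methyl-bearing carbon C18, and the resulting 2,4-cyclohexadienone would be trapped by a borylacrylate tethered through the C26 oxygen, giving the lactone-fused bicyclo[2.2.2]octenone boronate A3.
- For: rings D–F and five stereocentres form in one thermal operation, and the C31 boronate of A3 can be oxidized with retention. On the C30/C31 problem it is stronger than the chosen route, whose ring E closure is stereochemically less certain.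
- Against: both ortho carbons (C14 and C18) carry a methyl group, so the Claisen regiochemistry needs an extra bias. The diene faces differ at C18 only by methyl versus butenyl. Ring C must then be closed by a late C12–C21 bond onto the bicyclic C12=C13 alkene of A3, creating quaternary C12 in a crowded setting, and rings A and B remain.
- Comparison: the chosen plan sets C12 and C18 first and cheaply, and spends its risk later on oxygenated centres that are easier to correct.

Alternative 3: The four carbons of lactone F are cut at C25–C30 and C26–C28. Forward, dichloroketene A4 adds to the C25 exocyclic alkene of the bicyclo[3.2.1]octane to give spiro dichlorocyclobutanone A5.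
- For: a known reaction with dependable regiochemistry, whose chlorine atoms direct the later oxygen insertion and serve the Reformatsky closure. It is good enough that the chosen route uses it as step 13.
- Against, as a strategy: the addition of dichloroketene A4 builds one ring and one stereocentre and presupposes the whole bicycle with C12, C14 and C18 in place. It therefore does not say where the skeleton comes from, and its facial selectivity is inherited from that substrate.
- Comparison: the Michael–aldol annulation supplies exactly that substrate and sets four stereocentres, so the ketene step is kept as a tactic inside the chosen strategy.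

Key step: step 5

Remark: centres that are erased later (the methyl-bearing carbon in 2–7, C14 and C16 in 10–15, the C25 carbinol in 11 and 12) are drawn as the expected major epimer or left undefined; the other epimers converge on the same compounds.

## Route

Step 1
Reactants: 1 2-methylcyclopentan-1-one
Product: 2 trimethyl[(5-methylcyclopent-1-en-1-yl)oxy]silane
Conditions: LiN(iPr)2, THF, −78 °C; Me3SiCl, −78 °C → rt
Reagents that add atoms: chlorotrimethylsilane, C[Si](C)(C)Cl
Why: Kinetic deprotonation by the hindered amide takes the less substituted α-CH2 and O-silylation fixes that regiochemistry; the racemic methyl centre is enolized again in step 5 and needs no control.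

Step 2
Reactants: 2 silyl enol ether
Product: 3 5-methylcyclopent-2-en-1-one
Conditions: Pd(OAc)2 (1.05 equiv), MeCN, rt
Reagents that add atoms: none
Why: Saegusa–Ito dehydrogenation: the enolate of divalent palladium formed from the silyl enol ether undergoes β-hydride elimination on the side fixed in step 1, so the double bond appears away from the methyl group.

Step 3
Reactants: 3 5-methylcyclopent-2-en-1-one; 4 potassium trifluoro(prop-1-en-2-yl)borate
Product: 5 (4R)-2-methyl-4-(prop-1-en-2-yl)cyclopentan-1-one
Conditions: [Rh(cod)2]BF4 (3 mol %), (R)-BINAP (3.3 mol %), toluene/H2O (10:1), 100 °C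
Reagents that add atoms: none
Why: Hayashi–Miyaura rhodium-catalysed asymmetric 1,4-addition of an alkenylboron reagent; by analogy with the established sense for cyclopent-2-enone the (R)-BINAP catalyst should give the R centre (future C21), and the remote, epimerizable methyl centre does not matter.

Step 4
Reactants: 5 (4R)-ketone; 6 dimethyl carbonate
Product: 7 methyl (1S,3S,5R)-3-methyl-2-oxo-5-(prop-1-en-2-yl)cyclopentane-1-carboxylate
Conditions: NaH (2.2 equiv), THF, reflux; aq. HCl
Reagents that add atoms: none
Why: Claisen-type C-acylation under equilibrating conditions is driven by deprotonation of the product, which is possible only after acylation at the α-CH2 next to C21; the enolizable ester centre should settle trans to the isopropenyl group.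

Step 5
Reactants: 7 β-keto ester; 8 methacrolein
Product: 10 bicyclic ketol methyl 4-hydroxy-3,5-dimethyl-8-oxo-7-(prop-1-en-2-yl)bicyclo[3.2.1]octane-1-carboxylate, via Michael adduct 9 (not isolated)
Conditions: DBU (0.3 equiv), MeCN, 0 °C → rt
Reagents that add atoms: none
Why: DBU forms the stabilized enolate of the β-keto ester, which adds through C12 to the β-carbon C13 of 8 on the face opposite the C21 isopropenyl group and gives 9 with the ester cis to isopropenyl. Because C12 is then quaternary the C25 ketone can enolize only toward C18, and that enolate attacks the tethered C16 aldehyde in a 6-(enolendo)-exo-trig aldol that closes ring D across the cyclopentanone; the three-carbon tether reaches only the face that already carries C13, so C18 is set cis to C12 by geometry. The closest known reaction type is the base- or amine-catalysed Michael–aldol annulation of 2-alkoxycarbonyl cycloalkanones with enals to bicyclo[3.2.1]octan-8-ones and bicyclo[3.3.1]nonan-9-ones. C14 and C16 form under thermodynamic control (epimerizable aldehyde α-centre, reversible aldol), with the methyl expected equatorial (exo) and the hydroxyl axial and hydrogen-bonded to the C25 carbonyl; both centres are erased in steps 8 and 11. The step needs C12 to react before any other enolizable position, which the acidity of the β-keto ester secures, and it must stop before retro-Dieckmann opening of the doubly activated C25 ketone, which the aprotic medium and the non-nucleophilic amidine should secure.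

Step 6
Reactants: 10 bicyclic ketol
Product: 11 triol (C11 hydroxymethyl, C16 and C25 carbinols)
Conditions: LiAlH4, THF, −78 °C → rt; aq. NaOH work-up
Reagents that add atoms: none
Why: Hydride reduces the ester to the C11 primary alcohol and unavoidably the C25 ketone, which is restored in step 8 together with the C16 oxidation the route needs anyway; the C25 carbinol configuration (hydride from the C13–C16 flank) is irrelevant.

Step 7
Reactants: 11 triol
Product: 12 C11 tert-butyldiphenylsilyl ether of the triol
Conditions: tBuPh2SiCl, imidazole, DMF, 0 °C → rt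
Reagents that add atoms: tert-butyl(chloro)diphenylsilane, CC(C)(C)[Si](Cl)(c1ccccc1)c1ccccc1
Why: Silylation should discriminate the primary hydroxyl from the two secondary hydroxyls, each of which is flanked by a quaternary carbon.

Step 8
Reactants: 12 silyl ether diol
Product: 13 diketone (C16 and C25 ketones)
Conditions: Dess–Martin periodinane (3 equiv), NaHCO3, CH2Cl2, rt
Reagents that add atoms: none
Why: Dess–Martin oxidation converts both secondary carbinols without base, so the 1,3-diketone around quaternary C18 is not exposed to retro-Claisen cleavage; C14 becomes the only enolizable position.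

Step 9
Reactants: 13 diketone
Product: 14 triketone (C22 methyl ketone)
Conditions: O3, CH2Cl2/MeOH, −78 °C; Me2S, −78 °C → rt
Reagents that add atoms: ozone, [O-][O+]=O
Why: Ozonolysis of the only alkene unmasks the C22 methyl ketone; C21 becomes epimerizable, but exo is the stable arrangement on the two-carbon bridge.

Step 10
Reactants: 14 triketone
Product: 15 ketal diketone (2-methyl-1,3-dioxolan-2-yl at C21)
Conditions: HOCH2CH2OH, pyridinium p-toluenesulfonate, benzene, reflux (Dean–Stark)
Reagents that add atoms: ethane-1,2-diol, OCCO
Why: Acid-catalysed dioxolane formation should select the methyl ketone because the C16 and C25 carbonyls each adjoin a quaternary carbon; the ketal keeps C21 and C23 from being enolized or olefinated in steps 11 and 12.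

Step 11
Reactants: 15 ketal diketone
Product: 16 C14-quaternary diketone with C31 as CH2O-(4-methoxybenzyl)
Conditions: LiN(SiMe3)2, THF, −78 → 0 °C; 4-MeOC6H4CH2OCH2Cl, −78 °C → rt
Reagents that add atoms: 4-methoxybenzyl chloromethyl ether, COc1ccc(COCCl)cc1
Why: Only the C14=C16 enolate can form; enolates of this bicyclo[3.2.1]oct-2-ene type are alkylated from the exo face (syn to the one-carbon bridge C25, away from the ethano bridge), which puts C31 on the C25 side and the methyl endo as in the target.

Step 12
Reactants: 16 C14-quaternary diketone
Product: 17 C25 methylene ketone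
Conditions: Ph3PCH3Br, KN(SiMe3)2, toluene, 0 → 80 °C
Reagents that add atoms: methyltriphenylphosphonium bromide, C[P+](c1ccccc1)(c1ccccc1)c1ccccc1.[Br-]
Why: Salt-free Wittig methylenation; the bridging C25 carbonyl has its α-substituents tied back, whereas C16 now sits between two fully substituted carbons and should be left alone, and no alkoxide is present that could open the 1,3-diketone.

Step 13
Reactants: 17 C25 methylene ketone
Product: 18 spiro α,α-dichlorocyclobutanone at C25
Conditions: Cl3CCOCl, Zn(Cu), POCl3, Et2O, rt, ultrasound
Reagents that add atoms: trichloroacetyl chloride, ClC(=O)C(Cl)(Cl)Cl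
Why: Thermal [2+2] cycloaddition of dichloroketene made in the flask; its carbonyl carbon bonds to the unsubstituted terminus C26 and the CCl2 carbon (C30) to C25, and approach from the C13–C14–C16 flank is expected because the other face is covered by the exo ketal carbon C22 on C21.

Step 14
Reactants: 18 spiro dichlorocyclobutanone
Product: 19 α,α-dichloro γ-lactone (O27 between C26 and C28)
Conditions: mCPBA, NaHCO3, CH2Cl2, 0 °C → rt
Reagents that add atoms: 3-chloroperoxybenzoic acid, OOC(=O)c1cccc(Cl)c1
Why: Baeyer–Villiger oxidation of the strained, activated cyclobutanone; the electron-poor CCl2 carbon does not migrate, so oxygen enters on the CH2 side and the lactone has the required orientation.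

Step 15
Reactants: 19 dichloro γ-lactone
Product: 20 C31 alcohol
Conditions: DDQ, CH2Cl2/pH 7 buffer (10:1), 0 °C
Reagents that add atoms: none
Why: Oxidative cleavage of the 4-methoxybenzyl ether under buffered conditions frees the C31 hydroxyl and leaves silyl ether, ketal and dichlorolactone alone.

Step 16
Reactants: 20 C31 alcohol
Product: 21 C31 aldehyde
Conditions: Dess–Martin periodinane, NaHCO3, CH2Cl2, rt
Reagents that add atoms: none
Why: Neutral oxidation gives the non-enolizable aldehyde on quaternary C14 and avoids retro-aldol loss of the hydroxymethyl group.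

Step 17
Reactants: 21 C31 aldehyde
Product: 23 ring E hydroxy lactone, via chloro aldol 22 (not isolated)
Conditions: SmI2 (5 equiv), THF, −78 °C; then MeOH, −78 → −40 °C
Reagents that add atoms: none
Why: Samarium Reformatsky reaction: reduction of one C–Cl bond gives an enolate of trivalent samarium that adds to the tethered C31 aldehyde in a 6-(enolexo)-exo-trig closure through the boat form of ring D. Chelation of the oxophilic metal by the 1,3-related C16 ketone and aldehyde oxygens should hold O32 on the C16 flank, and reduction of the second C–Cl bond with protonation from the side of the samarium alkoxide should place H30 syn to O32.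

Step 18
Reactants: 23 ring E hydroxy lactone
Product: 24 C31 tert-butyldimethylsilyl ether
Conditions: tBuMe2SiOTf, 2,6-lutidine, CH2Cl2, −78 → 0 °C
Reagents that add atoms: tert-butyldimethylsilyl trifluoromethanesulfonate, CC(C)(C)[Si](C)(C)OS(=O)(=O)C(F)(F)F
Why: Silylation of the hindered C31 hydroxyl guards the β-hydroxy ketone and β-hydroxy lactone against retro-aldol and elimination in the basic coupling of step 24.

Step 19
Reactants: 24 C31 silyl ether
Product: 25 C11 alcohol
Conditions: Bu4NF, AcOH (1:1), THF, 0 °C → rt
Reagents that add atoms: none
Why: Buffered fluoride should remove the primary tert-butyldiphenylsilyl ether faster than the secondary tert-butyldimethylsilyl ether wedged between C14 and C30, and the acetic acid protects lactone and ketal.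

Step 20
Reactants: 25 C11 alcohol
Product: 26 C11 aldehyde
Conditions: Dess–Martin periodinane, NaHCO3, CH2Cl2, rt
Reagents that add atoms: none
Why: The only free hydroxyl is oxidized under neutral conditions to the aldehyde on quaternary C12.

Step 21
Reactants: 26 C11 aldehyde
Product: 27 C12 vinyl compound (C11=C10)
Conditions: CH2I2, Zn, Ti(OiPr)4, THF, rt
Reagents that add atoms: diiodomethane, ICI
Why: Takai methylenation with the zinc/titanium methylene reagent is non-basic and aldehyde-selective, so the lactone α-proton and the hindered C16 ketone are not touched; the new carbon is C10.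

Step 22
Reactants: 28 3-methylbut-2-enal
Product: 30 2-bromo-3-methylbut-2-enal, via dibromide 29 (not isolated)
Conditions: Br2, CH2Cl2, −10 °C; then Et3N, 0 °C → rt
Reagents that add atoms: bromine, BrBr
Why: Bromine addition to the enal followed by base-induced loss of HBr from the α,β-dibromide is the standard entry to α-bromo enals.

Step 23
Reactants: 30 2-bromo-3-methylbut-2-enal
Product: 31 methyl (2Z)-4-bromo-5-methylhexa-2,4-dienoate
Conditions: (CF3CH2O)2P(O)CH2CO2Me, KN(SiMe3)2, 18-crown-6, THF, −78 °C
Reagents that add atoms: methyl bis(2,2,2-trifluoroethyl)phosphonoacetate, COC(=O)CP(=O)(OCC(F)(F)F)OCC(F)(F)F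
Why: Still–Gennari olefination gives the (Z)-enoate under kinetic control; the Z geometry is what later lets the ester oxygen reach C2.

Step 24
Reactants: 27 C12 vinyl compound; 31 bromodienoate
Product: 33 ketal-protected dienoate (C9–C10 bond formed), via alkylborane 32 (not isolated)
Conditions: 9-BBN, THF, rt → 40 °C; then 31, Pd(dppf)Cl2 (10 mol %), AsPh3, Cs2CO3, DMF/H2O, rt
Reagents that add atoms: none
Why: 9-BBN adds anti-Markovnikov to the only alkene, and B-alkyl Suzuki–Miyaura coupling of the primary alkylborane with the vinyl bromide forms C9–C10 with retention of the diene geometry under mild carbonate conditions.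

Step 25
Reactants: 33 ketal-protected dienoate
Product: 34 keto dienoate (free C22 ketone and C31 hydroxyl)
Conditions: HF (48% aq.), MeCN, 0 °C → rt
Reagents that add atoms: water, O
Why: Aqueous HF in acetonitrile cleaves the hindered silyl ether and hydrolyses the dioxolane, while the dienoate, the lactone and the β-hydroxy ketone tolerate dilute acid.

Step 26
Reactants: 34 keto dienoate
Product: 35 target CNP0360620.3
Conditions: MeAlCl2 (4 equiv), CH2Cl2, −78 → −20 °C; aq. potassium sodium tartrate
Reagents that add atoms: none
Why: Proposed new method: MeAlCl2 complexes the C22 ketone and the tethered tetrasubstituted C9=C2 alkene attacks it through C9 (6-exo closure of ring B) to give a tertiary cation at C2, which the carbonyl oxygen of the (Z)-enoate captures to close ring A before chloride from the aluminate removes the O-methyl group as chloromethane; the closest known reaction types are the Lewis-acid ketone–ene/Prins cyclization of citronellal-type substrates and cation–olefin cyclizations terminated by an ester or carboxyl group. In the chair-like closure the C23 methyl should be equatorial and the aluminate oxygen axial (the axial site at C22 leans on C25/C26 and accepts oxygen more easily than methyl), and an open antiperiplanar arrangement that keeps the cationic CMe2 terminus away from the bulky aluminate puts C2 axial and the acrylate arm equatorial on C9, which is the target configuration at C9 and C22.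

## Compound list

1 | 2-methylcyclopentan-1-one (racemic) | CC1CCCC1=O | starting material
2 | trimethyl[(5-methylcyclopent-1-en-1-yl)oxy]silane (racemic) | CC1CCC=C1O[Si](C)(C)C | intermediate
3 | 5-methylcyclopent-2-en-1-one (racemic) | CC1CC=CC1=O | intermediate
4 | potassium trifluoro(prop-1-en-2-yl)borate | [K+].CC(=C)[B-](F)(F)F | starting material
5 | (4R)-2-methyl-4-(prop-1-en-2-yl)cyclopentan-1-one, C2 epimers | CC1C[C@@H](C(C)=C)CC1=O | intermediate
6 | dimethyl carbonate | COC(=O)OC | starting material
7 | methyl (1S,3S,5R)-3-methyl-2-oxo-5-(prop-1-en-2-yl)cyclopentane-1-carboxylate (ester trans to isopropenyl; the C3 epimer is equally usable) | COC(=O)[C@@H]1C(=O)[C@@H](C)C[C@H]1C(C)=C | intermediate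
8 | methacrolein (2-methylprop-2-enal) | CC(=C)C=O | starting material
9 | Michael adduct: 7 carrying a 2-methyl-3-oxopropyl chain on C12, anti to isopropenyl; mixture at C14 and C18 | COC(=O)[C@@]1(CC(C)C=O)C(=O)C(C)C[C@H]1C(C)=C | intermediate
10 | methyl 4-hydroxy-3,5-dimethyl-8-oxo-7-(prop-1-en-2-yl)bicyclo[3.2.1]octane-1-carboxylate; C12, C18, C21 as in the target, isopropenyl exo, C14 methyl exo (equatorial), C16 hydroxyl axial (syn to C25) | COC(=O)[C@]12C[C@@H](C)[C@@H](O)[C@](C)(C[C@H]1C(C)=C)C2=O | intermediate
11 | triol: 10 with C11 as CH2OH and C25 as carbinol (hydroxyl syn to the C20–C21 bridge) | OC[C@]12C[C@@H](C)[C@@H](O)[C@](C)(C[C@H]1C(C)=C)[C@@H]2O | intermediate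
12 | C11 tert-butyldiphenylsilyl ether of 11 | CC(C)(C)[Si](c1ccccc1)(c1ccccc1)OC[C@]12C[C@@H](C)[C@@H](O)[C@](C)(C[C@H]1C(C)=C)[C@@H]2O | intermediate
13 | diketone: 12 with C16 and C25 as ketones | CC(C)(C)[Si](c1ccccc1)(c1ccccc1)OC[C@]12C[C@@H](C)C(=O)[C@](C)(C[C@H]1C(C)=C)C2=O | intermediate
14 | triketone: 13 with exo acetyl (C22, C23) at C21 | CC(C)(C)[Si](c1ccccc1)(c1ccccc1)OC[C@]12C[C@@H](C)C(=O)[C@](C)(C[C@H]1C(C)=O)C2=O | intermediate
15 | 14 with the C22 ketone as 2-methyl-1,3-dioxolane | CC(C)(C)[Si](c1ccccc1)(c1ccccc1)OC[C@]12C[C@@H](C)C(=O)[C@](C)(C[C@H]1C1(C)OCCO1)C2=O | intermediate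
16 | 15 with C14 quaternary: exo CH2O-(4-methoxybenzyl) (C31), endo methyl | CC(C)(C)[Si](c1ccccc1)(c1ccccc1)OC[C@]12C[C@](COCc3ccc(OC)cc3)(C)C(=O)[C@](C)(C[C@H]1C1(C)OCCO1)C2=O | intermediate
17 | 16 with C25 as exocyclic methylene (C26) | CC(C)(C)[Si](c1ccccc1)(c1ccccc1)OC[C@]12C[C@](COCc3ccc(OC)cc3)(C)C(=O)[C@](C)(C[C@H]1C1(C)OCCO1)C2=C | intermediate
18 | spiro 2,2-dichlorocyclobutan-1-one at C25, CCl2 (C30) syn to the C13–C16 bridge | CC(C)(C)[Si](c1ccccc1)(c1ccccc1)OC[C@]12C[C@](COCc3ccc(OC)cc3)(C)C(=O)[C@](C)(C[C@H]1C1(C)OCCO1)[C@]24CC(=O)C4(Cl)Cl | intermediate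
19 | spiro α,α-dichloro-γ-butyrolactone (C25, C26, O27, C28, C30) | CC(C)(C)[Si](c1ccccc1)(c1ccccc1)OC[C@]12C[C@](COCc3ccc(OC)cc3)(C)C(=O)[C@](C)(C[C@H]1C1(C)OCCO1)[C@]24COC(=O)C4(Cl)Cl | intermediate
20 | 19 with free C31 hydroxymethyl | CC(C)(C)[Si](c1ccccc1)(c1ccccc1)OC[C@]12C[C@](CO)(C)C(=O)[C@](C)(C[C@H]1C1(C)OCCO1)[C@]24COC(=O)C4(Cl)Cl | intermediate
21 | 19 with C31 as aldehyde | CC(C)(C)[Si](c1ccccc1)(c1ccccc1)OC[C@]12C[C@](C=O)(C)C(=O)[C@](C)(C[C@H]1C1(C)OCCO1)[C@]24COC(=O)C4(Cl)Cl | intermediate
22 | chloro aldol: ring E closed, C30 bearing Cl (toward C13) and C31 hydroxyl (toward C16) | CC(C)(C)[Si](c1ccccc1)(c1ccccc1)OC[C@]13C[C@]4(C)C(=O)[C@](C)(C[C@H]1C5(C)OCCO5)[C@]31COC(=O)[C@@]1(Cl)[C@H]4O | intermediate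
23 | tetracyclic hydroxy lactone: rings C–F of the target with C11 as CH2O-SiPh2tBu and the C22 ketal | CC(C)(C)[Si](c1ccccc1)(c1ccccc1)OC[C@]13C[C@]4(C)C(=O)[C@](C)(C[C@H]1C5(C)OCCO5)[C@]31COC(=O)[C@@H]1[C@H]4O | intermediate
24 | 23 with C31 tert-butyldimethylsilyl ether | CC(C)(C)[Si](c1ccccc1)(c1ccccc1)OC[C@]13C[C@]4(C)C(=O)[C@](C)(C[C@H]1C5(C)OCCO5)[C@]31COC(=O)[C@@H]1[C@H]4O[Si](C)(C)C(C)(C)C | intermediate
25 | 24 with free C11 hydroxymethyl | OC[C@]13C[C@]4(C)C(=O)[C@](C)(C[C@H]1C5(C)OCCO5)[C@]31COC(=O)[C@@H]1[C@H]4O[Si](C)(C)C(C)(C)C | intermediate
26 | 24 with C11 as aldehyde | O=C[C@]13C[C@]4(C)C(=O)[C@](C)(C[C@H]1C5(C)OCCO5)[C@]31COC(=O)[C@@H]1[C@H]4O[Si](C)(C)C(C)(C)C | intermediate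
27 | 24 with vinyl (C11=C10) on C12 | C=C[C@]13C[C@]4(C)C(=O)[C@](C)(C[C@H]1C5(C)OCCO5)[C@]31COC(=O)[C@@H]1[C@H]4O[Si](C)(C)C(C)(C)C | intermediate
28 | 3-methylbut-2-enal | CC(C)=CC=O | starting material
29 | 2,3-dibromo-3-methylbutanal | CC(C)(Br)C(Br)C=O | intermediate
30 | 2-bromo-3-methylbut-2-enal | CC(C)=C(Br)C=O | intermediate
31 | methyl (2Z)-4-bromo-5-methylhexa-2,4-dienoate | COC(=O)/C=C\C(Br)=C(C)C | intermediate
32 | B-alkyl-9-borabicyclo[3.3.1]nonane from 27 (boron on C10) | C12CCCC(CCC1)B2CC[C@]13C[C@]4(C)C(=O)[C@](C)(C[C@H]1C5(C)OCCO5)[C@]31COC(=O)[C@@H]1[C@H]4O[Si](C)(C)C(C)(C)C | intermediate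
33 | 24-type core with the chain C11H2–C10H2–C9(=CMe2)–CH=CH–CO2Me (2Z) on C12 | COC(=O)/C=C\C(=C(C)C)CC[C@]13C[C@]4(C)C(=O)[C@](C)(C[C@H]1C5(C)OCCO5)[C@]31COC(=O)[C@@H]1[C@H]4O[Si](C)(C)C(C)(C)C | intermediate
34 | 33 with free C22 methyl ketone and free C31 hydroxyl | COC(=O)/C=C\C(=C(C)C)CC[C@]13C[C@]4(C)C(=O)[C@](C)(C[C@H]1C(C)=O)[C@]31COC(=O)[C@@H]1[C@H]4O | intermediate
35 | CNP0360620.3 | CC1(C)OC(=O)C=C[C@]12CC[C@]13C[C@]4(C)C(=O)[C@](C)(C[C@H]1[C@@]2(C)O)[C@]31COC(=O)[C@@H]1[C@H]4O | target

## Step count and least certain steps

Total step count: 26 (24 on the main line, 2 for coupling partner 31). Longest linear sequence: 24 steps (steps 1–21 and 24–26).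

Step 26 (Prins spirolactonization, new). Most likely failure: the C2 cation loses a proton or picks up chloride before the ester oxygen reaches it, because capture needs the acrylate arm to rotate out of conjugation; closure through a synclinal, ene-like arrangement, which would invert C9, is the second concern.

Step 5 (key step). Most likely failure: the aldol stage stalls or reverses, or the doubly activated C25 ketone is opened by retro-Dieckmann fragmentation, because the closure creates the second quaternary bridgehead in a reversible step. Fallback from 9 back to 10: 9 is isolated after Michael addition with catalytic Et3N and its aldehyde is masked as the dimethyl acetal F1 (HC(OMe)3, MeOH, pyridinium p-toluenesulfonate). The lithium enolate of F1, which can form only at C18, is brominated with N-bromosuccinimide at −78 °C to the α-bromo ketone F2. Mild aqueous acid frees the bromo keto aldehyde F3, and SmI2 in THF at −78 °C generates the C18 enolate reductively and closes it irreversibly on C16 to give 10.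

Step 17 (ring E). Most likely failure: poor control of the relative configuration at C30 and C31 (closure through a chelate between enolate and aldehyde oxygens on the C13 flank), or elimination of the C31 oxygen during the second reduction. Fallback from 19 back to 23: Zn and AcOH remove both chlorines to give lactone F4, DDQ frees alcohol F5, and Dess–Martin oxidation gives aldehyde F6. In F6 only the lactone is enolizable, so catalytic KOtBu in THF/tBuOH closes ring E by a reversible aldol that can settle on the more stable arrangement, with O32 and the lactone carbonyl on opposite flanks, giving 23.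

Step 13 (ketene cycloaddition). Most likely failure: slow addition to an alkene flanked by two quaternary bridgeheads, or approach from the ethano-bridge face. Fallback from 16 back to 23: Wittig methoxymethylenation of the C25 ketone (Ph3P=CHOMe) gives enol ether F7, and mild aqueous acid gives the C25 carbaldehyde F8. Its potassium enolate is alkylated with methyl bromoacetate on the face away from the C21 ketal to give the quaternary aldehyde ester F9, and NaBH4 reduces the aldehyde so that the alkoxide lactonizes to lactone F4. Lactone F4 then follows the fallback for step 17 through alcohol F5 and aldehyde F6 to 23.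

Step 11 (C14 alkoxymethylation). Most likely failure: O-alkylation of the tetrasubstituted enolate by the hard chloromethyl ether, or partial attack from the endo face. Fallback from 15 back to 16: the enolate is trapped as the trimethylsilyl enol ether F10 (LiN(SiMe3)2, Me3SiCl), which undergoes Lewis-acid hydroxymethylation with aqueous formaldehyde and Yb(OTf)3 at carbon to give the hydroxymethyl ketone F11. 4-Methoxybenzyl trichloroacetimidate with a catalytic acid then gives 16.

## Further compounds

F1 | step 5 | dimethyl acetal of Michael adduct 9 | COC(=O)[C@@]1(CC(C)C(OC)OC)C(=O)C(C)C[C@H]1C(C)=C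
F2 | step 5 | C18 bromide of F1 | COC(=O)[C@@]1(CC(C)C(OC)OC)C(=O)C(C)(Br)C[C@H]1C(C)=C
F3 | step 5 | C18-bromo keto aldehyde | COC(=O)[C@@]1(CC(C)C=O)C(=O)C(C)(Br)C[C@H]1C(C)=C
F4 | step 17 | dechlorinated spiro γ-lactone (19 without chlorine) | CC(C)(C)[Si](c1ccccc1)(c1ccccc1)OC[C@]12C[C@](COCc3ccc(OC)cc3)(C)C(=O)[C@](C)(C[C@H]1C1(C)OCCO1)[C@]24COC(=O)C4
F5 | step 17 | F4 with free C31 hydroxymethyl | CC(C)(C)[Si](c1ccccc1)(c1ccccc1)OC[C@]12C[C@](CO)(C)C(=O)[C@](C)(C[C@H]1C1(C)OCCO1)[C@]24COC(=O)C4
F6 | step 17 | F4 with C31 as aldehyde | CC(C)(C)[Si](c1ccccc1)(c1ccccc1)OC[C@]12C[C@](C=O)(C)C(=O)[C@](C)(C[C@H]1C1(C)OCCO1)[C@]24COC(=O)C4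
F7 | step 13 | C25 methoxymethylene enol ether of 16 | CC(C)(C)[Si](c1ccccc1)(c1ccccc1)OC[C@]12C[C@](COCc3ccc(OC)cc3)(C)C(=O)[C@](C)(C[C@H]1C1(C)OCCO1)C2=COC
F8 | step 13 | C25 carbaldehyde (C25 epimers) | CC(C)(C)[Si](c1ccccc1)(c1ccccc1)OC[C@]12C[C@](COCc3ccc(OC)cc3)(C)C(=O)[C@](C)(C[C@H]1C1(C)OCCO1)C2C=O
F9 | step 13 | C25 quaternary aldehyde with CH2CO2Me syn to the C13–C16 bridge | CC(C)(C)[Si](c1ccccc1)(c1ccccc1)OC[C@]12C[C@](COCc3ccc(OC)cc3)(C)C(=O)[C@](C)(C[C@H]1C1(C)OCCO1)[C@]2(CC(=O)OC)C=O
F10 | step 11 | C14=C16 trimethylsilyl enol ether of 15 | CC(C)(C)[Si](c1ccccc1)(c1ccccc1)OC[C@]12CC(C)=C(O[Si](C)(C)C)[C@](C)(C[C@H]1C1(C)OCCO1)C2=O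
F11 | step 11 | C14 hydroxymethyl ketone | CC(C)(C)[Si](c1ccccc1)(c1ccccc1)OC[C@]12C[C@](CO)(C)C(=O)[C@](C)(C[C@H]1C1(C)OCCO1)C2=O
A1 | alternative 1 | divinyl ketone | C=CC(=O)C=C
A2 | alternative 1 | isotwistane with ring B ketone at C22 and sulfone at C11 | O=C1CC[C@H](S(=O)(=O)c2ccccc2)[C@]23C[C@]4(C)C(=O)[C@](C)(C[C@@H]12)[C@@]3(CO[Si](C)(C)C(C)(C)C)CC45OCCO5
A3 | alternative 2 | lactone-fused bicyclo[2.2.2]octenone C31 boronate | COC(=O)CCCC1=C[C@]2(C)C(=O)[C@](C)(C/C=C/C)[C@]13COC(=O)[C@@H]3[C@H]2B4OC(C)(C)C(C)(C)O4
A4 | alternative 3 | dichloroketene | ClC(Cl)=C=O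
A5 | alternative 3 | spiro α,α-dichlorocyclobutanone at C25 with the C11 ester | COC(=O)[C@]12C[C@@](C)(COCc3ccc(OC)cc3)C(=O)[C@](C)(C[C@H]1C4(C)OCCO4)[C@]25CC(=O)C5(Cl)Cl
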